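The ten-membered carbocycle is cut between C5, the CH of the (Z)-C4=C5 alkene on the furanone, and C6, the O-bearing carbon of the γ-lactone (germacrane numbering). That bond joins an alkenyl carbon to an allylic carbinol carbon, so it is made by an intramolecular Nozaki–Hiyama–Kishi addition: a (Z)-alkenyl iodide on the finished 3(2H)-furanone adds to a C6 aldehyde that is stored as a γ-lactol with the C12 hydroxyl. One operation closes the oxygen-bridged ten-membered ring and sets C6 under control of C7 and C8; oxidation of the resulting 1,4-diol then gives the lactone. C7 and C8 are relayed from purchased C11 in one aldol; C10 comes from (S)-lactic acid.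

Key step: step 16

Remark: germacrane numbering is used throughout (C1 furanone carbonyl, C3 and C10 the carbons bridged by the furanone oxygen, C6 and C12 the lactone carbinol and carbonyl carbons, C8 the ester carbinol); lactone 12 is assumed to be purchasable as the single (S) enantiomer.

Step 1
Reactants: 1 (S)-lactic acid; 2 pivalaldehyde
Product: 3 (2S,5S)-2-tert-butyl-5-methyl-1,3-dioxolan-4-one
Conditions: TsOH (cat.), H2SO4 (cat.), pentane, reflux, Dean–Stark; recrystallisation at −78 °C
Reagents that add atoms: none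
Why: Acid-catalysed acetalisation (self-regeneration-of-stereocentres auxiliary); the cis-2,5 acetal is the thermodynamic and crystalline isomer, so the acetal centre (2S) is set by the lactic acid centre.

Step 2
Reactants: 3; 4 allyl bromide
Product: 6 (2S,5R)-5-allyl-2-tert-butyl-5-methyl-1,3-dioxolan-4-one, via lithium enolate 5 (not isolated)
Conditions: LiN(i-Pr)2, THF, −78 °C; then 4, −78 to −30 °C
Reagents that add atoms: none
Why: Diastereoselective alkylation of the dioxolanone enolate (self-regeneration of stereocentres); the tert-butyl group blocks one face of the planar enolate, allyl bromide enters trans to it, and the quaternary centre (later C10, R) forms with overall retention.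

Step 3
Reactants: 6
Product: 7 (2S,5R)-5-allyl-2-tert-butyl-5-methyl-1,3-dioxolan-4-ol (mixture at C4)
Conditions: i-Bu2AlH (1.1 equiv), CH2Cl2, −78 °C; aq. potassium sodium tartrate
Reagents that add atoms: none
Why: Half-reduction of the lactone-type carbonyl (tetrahedral aluminate stable at −78 °C) gives the cyclic hemiacetal, a masked α-hydroxy aldehyde; the quaternary centre is not involved.

Step 4
Reactants: 7
Product: 9 (R)-3-methylhex-5-en-1-yn-3-ol, via (R)-2-hydroxy-2-methylpent-4-enal 8 (not isolated)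
Conditions: dimethyl (1-diazo-2-oxopropyl)phosphonate, K2CO3, MeOH, 0 °C to rt
Reagents that add atoms: dimethyl (1-diazo-2-oxopropyl)phosphonate, CC(=O)C(=[N+]=[N-])P(=O)(OC)OC
Why: Ohira–Bestmann (Seyferth–Gilbert) homologation; in basic methanol the hemiacetal releases pivalaldehyde and the non-enolisable aldehyde 8, which the diazophosphonate anion converts into the terminal alkyne (C1≡C2) without touching the quaternary centre.

Step 5
Reactants: 9
Product: 10 (R)-trimethyl[(3-methylhex-5-en-1-yn-3-yl)oxy]silane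
Conditions: TMSCl, imidazole, DMF, 0 °C to rt
Reagents that add atoms: chlorotrimethylsilane, C[Si](C)(C)Cl
Why: Silylation of the tertiary propargylic alcohol prevents retro-aldol cleavage and proton transfer in the aldol step; the TMS group is chosen because step 10 removes it without an extra operation.

Step 6
Reactants: 10
Product: 11 (R)-3-methyl-3-(trimethylsilyloxy)pent-4-ynal
Conditions: O3, CH2Cl2, −78 °C (Sudan red 7B end point); then PPh3, −78 °C to rt
Reagents that add atoms: ozone, [O-][O+]=O
Why: Ozonolysis with reductive work-up; the terminal alkene reacts far faster with ozone than the terminal alkyne, so only the allyl group is cleaved to the C8 aldehyde.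

Step 7
Reactants: 12 (S)-4-methyldihydrofuran-2(3H)-one; 11
Product: 14 (3R,4S)-3-[(1R,3R)-1-hydroxy-3-methyl-3-(trimethylsilyloxy)pent-4-yn-1-yl]-4-methyldihydrofuran-2(3H)-one, via lactone lithium enolate 13 (not isolated)
Conditions: LiN(i-Pr)2, THF, −78 °C; then 11, −78 °C; aq. NH4Cl at −78 °C
Reagents that add atoms: none
Why: Lithium enolate aldol addition through a Zimmerman–Traxler chair; the ring-locked E(O)-enolate should give the 7,8-anti adduct and the aldehyde approaches anti to the C11 methyl group, so C7 (trans on the ring) and C8 are both set in one event from the purchased C11 centre.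

Step 8
Reactants: 14
Product: 15 (3R,4S)-3-[(1R,3R)-1-(tert-butyldimethylsilyloxy)-3-methyl-3-(trimethylsilyloxy)pent-4-yn-1-yl]-4-methyldihydrofuran-2(3H)-one
Conditions: TBSOTf, 2,6-lutidine, CH2Cl2, −78 °C
Reagents that add atoms: tert-butyldimethylsilyl trifluoromethanesulfonate, CC(C)(C)[Si](C)(C)OS(=O)(=O)C(F)(F)F
Why: Silyl ether formation; the secondary TBS ether masks O8 through the hydride, organolithium and oxidation steps and keeps O8 out of every later ring closure.

Step 9
Reactants: 15
Product: 16 (3R,4S)-3-[(1R,3R)-1-(tert-butyldimethylsilyloxy)-3-methyl-3-(trimethylsilyloxy)pent-4-yn-1-yl]-4-methyltetrahydrofuran-2-ol (anomeric mixture)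
Conditions: i-Bu2AlH (1.2 equiv), CH2Cl2, −78 °C; aq. potassium sodium tartrate
Reagents that add atoms: none
Why: Lactone-to-lactol half-reduction, possible at this stage because the molecule carries no ketone yet; C6 reaches the aldehyde level and C12 the alcohol level.

Step 10
Reactants: 16
Product: 17 (3R,5R)-5-(tert-butyldimethylsilyloxy)-5-[(3R,4S)-2-methoxy-4-methyltetrahydrofuran-3-yl]-3-methylpent-1-yn-3-ol (anomeric mixture)
Conditions: PPTS (cat.), MeOH, rt
Reagents that add atoms: methanol, CO
Why: Acid-catalysed acetalisation turns the lactol into its methyl acetal and in the same operation cleaves the labile tertiary TMS ether, freeing the propargylic alcohol needed for furanone formation.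

Step 11
Reactants: 18 propargyl alcohol
Product: 20 (Z)-3-iodo-2-methylprop-2-en-1-ol, via alkenylmagnesium alkoxide 19 (not isolated)
Conditions: MeMgBr (2.5 equiv), CuI (10 mol %), THF, −10 °C to rt; then I2, −10 °C
Reagents that add atoms: methylmagnesium bromide, C[Mg]Br; iodine, II
Why: Copper-catalysed anti-carbomagnesiation of the propargyl alkoxide (methyl to the internal carbon, magnesium held cis to the alkoxide in 19) followed by iodinolysis with retention gives the (Z)-alkenyl iodide.

Step 12
Reactants: 20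
Product: 22 (Z)-3-iodo-2-methylacrylic acid, via (Z)-3-iodo-2-methylacrylaldehyde 21 (not isolated)
Conditions: TEMPO (20 mol %), PhI(OAc)2 (2.2 equiv), MeCN/H2O 1:1, rt
Reagents that add atoms: water, O
Why: Oxoammonium (TEMPO) oxidation in aqueous acetonitrile takes the allylic alcohol through aldehyde 21 and its hydrate to the acid under near-neutral conditions that should preserve the Z geometry.

Step 13
Reactants: 22
Product: 24 (Z)-3-iodo-N-methoxy-N,2-dimethylacrylamide, via acyl imidazole 23 (not isolated)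
Conditions: CDI, CH2Cl2, rt; then MeNH(OMe)·HCl, rt
Reagents that add atoms: N,O-dimethylhydroxylamine hydrochloride, CNOC.Cl
Why: Weinreb amide formation through the acyl imidazole avoids acid chloride conditions that could isomerise the iodoalkene.

Step 14
Reactants: 17; 24
Product: 26 (1Z,6R,8R)-8-(tert-butyldimethylsilyloxy)-6-hydroxy-1-iodo-8-[(3R,4S)-2-methoxy-4-methyltetrahydrofuran-3-yl]-2,6-dimethyloct-1-en-4-yn-3-one, via dilithium alkoxide acetylide 25 (not isolated)
Conditions: n-BuLi (2.05 equiv), THF, −78 to −20 °C; then 24, −78 to −20 °C; aq. NH4Cl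
Reagents that add atoms: none
Why: Acylation of a lithium acetylide with a Weinreb amide; the chelated tetrahedral intermediate stops at the ketone, the O10 alkoxide is a spectator, and exactly two equivalents of base leave no alkyllithium for iodine–lithium exchange.

Step 15
Reactants: 26
Product: 28 (R)-2-{(R)-2-(tert-butyldimethylsilyloxy)-2-[(3R,4S)-2-hydroxy-4-methyltetrahydrofuran-3-yl]ethyl}-5-[(Z)-1-iodoprop-1-en-2-yl]-2-methylfuran-3(2H)-one (anomeric mixture), via furanone methyl acetal 27 (not isolated)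
Conditions: (p-CF3C6H4)3PAuCl (5 mol %), AgOTf (5 mol %), toluene, rt, dark; then 0.5 M HCl, THF, 0 °C to rt
Reagents that add atoms: water, O
Why: Cationic monovalent gold-catalysed hydrative cycloisomerisation of a γ-hydroxy ynone to a 3(2H)-furanone (hydration at C1, attack of O10 on C3, loss of water), followed in the same flask by acid hydrolysis of the methyl acetal to the lactol; no stereocentre is touched.

Step 16
Reactants: 28
Product: 30 (4Z,6R,7S,8R,10R,11S)-8-(tert-butyldimethylsilyloxy)-6,12-dihydroxy-3,10-epoxygermacra-2,4-dien-1-one, via alkenylchromium hydroxy aldehyde 29 (not isolated)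
Conditions: CrCl2 (10 equiv), NiCl2 (2 mol %), degassed DMSO, rt, slow addition of 28 to 0.002 M
Reagents that add atoms: none
Why: Nozaki–Hiyama–Kishi reaction: zerovalent nickel formed from NiCl2 and CrCl2 inserts into the C5–I bond with retention of the Z geometry, transmetalation gives the alkenyl trivalent chromium species 29, and this adds to the C6 aldehyde that the γ-lactol releases by ring–chain tautomerism (lactols serve as aldehyde surrogates in chromium-mediated allylations and Takai olefinations). The closest known reaction type is the nickel/chromium-mediated macrocyclisation of iodoalkenyl aldehydes to medium and large rings. The ring closed is the ten-membered carbocycle C1–C10 (nine-membered through the furanone oxygen), by exo-trig attack on the carbonyl so that O6 ends outside the ring. The new C6 stereocentre is controlled by C7 and C8: Felkin–Anh addition with the C7–C8 bond antiperiplanar to the incoming alkenylchromium, which is also the geometry the later trans-fused lactone requires, and the 1,3-anti preference exerted by the C8 silyl ether are mutually reinforcing and both lead to 6R (O6 syn to C11, anti to O8). The step needs chemoselectivity for the aldehyde over the furanone carbonyl and tolerance of two free hydroxyl groups, which the carbonyl selectivity and low basicity of organochromium reagents provide, and it needs ring closure to outrun dimerisation, which high dilution and the rigid (Z)-alkenyl furanone turn secure.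

Step 17
Reactants: 30
Product: 32 (4Z,6R,7S,8R,10R,11S)-8-(tert-butyldimethylsilyloxy)-3,10-epoxy-1-oxogermacra-2,4-dien-12,6-olide, via macrocyclic lactol 31 (not isolated)
Conditions: TEMPO (20 mol %), PhI(OAc)2 (2.5 equiv), CH2Cl2, rt
Reagents that add atoms: none
Why: Oxoammonium oxidative lactonisation of a 1,4-diol; the primary C12 alcohol is oxidised first, the aldehyde is trapped by O6 as lactol 31, and this is oxidised to the γ-lactone, with C6 and C11 keeping their configuration.

Step 18
Reactants: 32
Product: 33 (4Z,6R,7R,8R,10R,11S)-8-hydroxy-3,10-epoxy-1-oxogermacra-2,4-dien-12,6-olide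
Conditions: HF·pyridine, THF/pyridine, 0 °C to rt
Reagents that add atoms: none
Why: Fluoride-mediated desilylation under buffered, non-basic conditions frees O8 without opening or migrating the lactone.

Step 19
Reactants: 33; 34 angelic acid
Product: 36 (4Z,6R,7R,8R,10R,11S)-8-[(Z)-2-methylbut-2-enoyloxy]-3,10-epoxy-1-oxogermacra-2,4-dien-12,6-olide (target), via mixed anhydride 35 (not isolated)
Conditions: 34, 2,4,6-trichlorobenzoyl chloride, Et3N, toluene, rt; then 33, toluene, 80 °C
Reagents that add atoms: none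
Why: Yamaguchi esterification; the mixed anhydride 35 acylates the C8 alcohol on heating without a nucleophilic catalyst, conditions under which the Z (angelate) geometry should be retained.

Compound list
1 | (S)-lactic acid | C[C@H](O)C(=O)O | starting material
2 | pivalaldehyde | CC(C)(C)C=O | starting material
3 | (2S,5S)-2-tert-butyl-5-methyl-1,3-dioxolan-4-one | C[C@@H]1O[C@H](C(C)(C)C)OC1=O | intermediate
4 | allyl bromide | C=CCBr | starting material
5 | lithium enolate of 3 | [Li]OC1=C(C)O[C@H](C(C)(C)C)O1 | intermediate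
6 | (2S,5R)-5-allyl-2-tert-butyl-5-methyl-1,3-dioxolan-4-one | C[C@]1(CC=C)O[C@H](C(C)(C)C)OC1=O | intermediate
7 | (2S,5R)-5-allyl-2-tert-butyl-5-methyl-1,3-dioxolan-4-ol (mixture at C4) | C[C@]1(CC=C)O[C@H](C(C)(C)C)OC1O | intermediate
8 | (R)-2-hydroxy-2-methylpent-4-enal | C=CC[C@@](C)(O)C=O | intermediate
9 | (R)-3-methylhex-5-en-1-yn-3-ol | C#C[C@](C)(O)CC=C | intermediate
10 | (R)-trimethyl[(3-methylhex-5-en-1-yn-3-yl)oxy]silane | C#C[C@](C)(O[Si](C)(C)C)CC=C | intermediate
11 | (R)-3-methyl-3-(trimethylsilyloxy)pent-4-ynal | O=CC[C@@](C)(O[Si](C)(C)C)C#C | intermediate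
12 | (S)-4-methyldihydrofuran-2(3H)-one | C[C@@H]1COC(=O)C1 | starting material
13 | lithium enolate of 12 | C[C@@H]1COC(O[Li])=C1 | intermediate
14 | (3R,4S)-3-[(1R,3R)-1-hydroxy-3-methyl-3-(trimethylsilyloxy)pent-4-yn-1-yl]-4-methyldihydrofuran-2(3H)-one | O[C@H](C[C@@](C)(O[Si](C)(C)C)C#C)[C@@H]1C(=O)OC[C@H]1C | intermediate
15 | (3R,4S)-3-[(1R,3R)-1-(tert-butyldimethylsilyloxy)-3-methyl-3-(trimethylsilyloxy)pent-4-yn-1-yl]-4-methyldihydrofuran-2(3H)-one | CC(C)(C)[Si](C)(C)O[C@H](C[C@@](C)(O[Si](C)(C)C)C#C)[C@@H]1C(=O)OC[C@H]1C | intermediate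
16 | (3R,4S)-3-[(1R,3R)-1-(tert-butyldimethylsilyloxy)-3-methyl-3-(trimethylsilyloxy)pent-4-yn-1-yl]-4-methyltetrahydrofuran-2-ol (anomeric mixture) | CC(C)(C)[Si](C)(C)O[C@H](C[C@@](C)(O[Si](C)(C)C)C#C)[C@@H]1C(O)OC[C@H]1C | intermediate
17 | (3R,5R)-5-(tert-butyldimethylsilyloxy)-5-[(3R,4S)-2-methoxy-4-methyltetrahydrofuran-3-yl]-3-methylpent-1-yn-3-ol (anomeric mixture) | CC(C)(C)[Si](C)(C)O[C@H](C[C@@](C)(O)C#C)[C@@H]1C(OC)OC[C@H]1C | intermediate
18 | propargyl alcohol | C#CCO | starting material
19 | (Z)-alkenylmagnesium bromide alkoxide from carbomagnesiation of 18 | Br[Mg]/C=C(/C)CO[Mg]Br | intermediate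
20 | (Z)-3-iodo-2-methylprop-2-en-1-ol | OC/C(C)=C\I | intermediate
21 | (Z)-3-iodo-2-methylacrylaldehyde | O=C/C(C)=C\I | intermediate
22 | (Z)-3-iodo-2-methylacrylic acid | OC(=O)/C(C)=C\I | intermediate
23 | (Z)-1-(3-iodo-2-methylacryloyl)imidazole | O=C(/C(C)=C\I)n1ccnc1 | intermediate
24 | (Z)-3-iodo-N-methoxy-N,2-dimethylacrylamide | CON(C)C(=O)/C(C)=C\I | intermediate
25 | dilithium alkoxide acetylide of 17 | CC(C)(C)[Si](C)(C)O[C@H](C[C@@](C)(O[Li])C#C[Li])[C@@H]1C(OC)OC[C@H]1C | intermediate
26 | (1Z,6R,8R)-8-(tert-butyldimethylsilyloxy)-6-hydroxy-1-iodo-8-[(3R,4S)-2-methoxy-4-methyltetrahydrofuran-3-yl]-2,6-dimethyloct-1-en-4-yn-3-one | CC(C)(C)[Si](C)(C)O[C@H](C[C@@](C)(O)C#CC(=O)/C(C)=C\I)[C@@H]1C(OC)OC[C@H]1C | intermediate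
27 | (R)-2-{(R)-2-(tert-butyldimethylsilyloxy)-2-[(3R,4S)-2-methoxy-4-methyltetrahydrofuran-3-yl]ethyl}-5-[(Z)-1-iodoprop-1-en-2-yl]-2-methylfuran-3(2H)-one | CC(C)(C)[Si](C)(C)O[C@H](C[C@@]1(C)OC(=CC1=O)/C(C)=C\I)[C@@H]1C(OC)OC[C@H]1C | intermediate
28 | (R)-2-{(R)-2-(tert-butyldimethylsilyloxy)-2-[(3R,4S)-2-hydroxy-4-methyltetrahydrofuran-3-yl]ethyl}-5-[(Z)-1-iodoprop-1-en-2-yl]-2-methylfuran-3(2H)-one (anomeric mixture) | CC(C)(C)[Si](C)(C)O[C@H](C[C@@]1(C)OC(=CC1=O)/C(C)=C\I)[C@@H]1C(O)OC[C@H]1C | intermediate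
29 | alkenylchromium dichloride of the open hydroxy aldehyde form of 28 (trivalent chromium) | CC(C)(C)[Si](C)(C)O[C@H](C[C@@]1(C)OC(=CC1=O)/C(C)=C\[Cr](Cl)Cl)[C@H](C=O)[C@H](C)CO | intermediate
30 | (4Z,6R,7S,8R,10R,11S)-8-(tert-butyldimethylsilyloxy)-6,12-dihydroxy-3,10-epoxygermacra-2,4-dien-1-one | CC(C)(C)[Si](C)(C)O[C@@H]1C[C@@]2(C)OC(=CC2=O)/C(C)=C\[C@@H](O)[C@@H]1[C@H](C)CO | intermediate
31 | (4Z,6R,7S,8R,10R,11S)-8-(tert-butyldimethylsilyloxy)-12-hydroxy-3,10:6,12-diepoxygermacra-2,4-dien-1-one (mixture at C12) | CC(C)(C)[Si](C)(C)O[C@@H]1C[C@@]2(C)OC(=CC2=O)/C(C)=C\[C@H]2OC(O)[C@@H](C)[C@@H]21 | intermediate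
32 | (4Z,6R,7S,8R,10R,11S)-8-(tert-butyldimethylsilyloxy)-3,10-epoxy-1-oxogermacra-2,4-dien-12,6-olide | CC(C)(C)[Si](C)(C)O[C@@H]1C[C@@]2(C)OC(=CC2=O)/C(C)=C\[C@H]2OC(=O)[C@@H](C)[C@@H]21 | intermediate
33 | (4Z,6R,7R,8R,10R,11S)-8-hydroxy-3,10-epoxy-1-oxogermacra-2,4-dien-12,6-olide | O[C@@H]1C[C@@]2(C)OC(=CC2=O)/C(C)=C\[C@H]2OC(=O)[C@@H](C)[C@@H]21 | intermediate
34 | angelic acid, (Z)-2-methylbut-2-enoic acid | C/C=C(/C)C(=O)O | starting material
35 | angelic 2,4,6-trichlorobenzoic anhydride | C/C=C(/C)C(=O)OC(=O)c1c(Cl)cc(Cl)cc1Cl | intermediate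
36 | (4Z,6R,7R,8R,10R,11S)-8-[(Z)-2-methylbut-2-enoyloxy]-3,10-epoxy-1-oxogermacra-2,4-dien-12,6-olide | C/C=C(/C)C(=O)O[C@@H]1C[C@@]2(C)OC(=CC2=O)/C(C)=C\[C@H]2OC(=O)[C@@H](C)[C@@H]21 | target

Total step count: 19. Longest linear sequence: 16 steps (steps 1–10 and 14–19); steps 11–13 make the side fragment 24.

Steps most likely to fail

Step 16. What may go wrong: addition to the wrong face of the C6 aldehyde, which would give the 6-epimeric carbinol and, after step 17, a cis-fused lactone. Slow release of the aldehyde from the lactol would also favour protodehalogenation and oligomerisation. Fallback (correction by inversion instead of substrate control): setting out from 28, the cyclisation product of opposite configuration at C6, the 6-epimeric diol F1, is carried through the TEMPO/PhI(OAc)2 lactonisation to the cis-fused 6-epi-lactone F2. Saponification with LiOH (THF/H2O, 0 °C) and careful acidification gives the 6S hydroxy acid F3. Mitsunobu lactonisation (PPh3, diisopropyl azodicarboxylate, toluene, 0 °C) then closes the lactone with inversion at C6 and returns to the route at 32.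

Step 15. What may go wrong: Lewis-acid-induced Z-to-E isomerisation of the β-iodo enone, or a competing 1,3-hydroxyl shift (Meyer–Schuster pathway) instead of hydration at C1. Fallback (stepwise 1,3-diketone route that avoids the ynone): setting out from 17, Markovnikov hydration of the terminal alkyne (Hg(OTf)2 cat., tetramethylurea, MeCN/H2O) gives the α-hydroxy methyl ketone F4. Its dianion (LiN(i-Pr)2, 2.2 equiv, THF, −78 °C) adds to (Z)-3-iodo-2-methylacrylaldehyde 21, isolated for this purpose after MnO2 oxidation of 20, to give the β-hydroxy ketone F5. Dess–Martin oxidation gives the 1,3-diketone F6, and TsOH in wet THF effects cyclodehydration to the 3(2H)-furanone together with acetal hydrolysis, returning to the route at 28.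

Step 19. What may go wrong: isomerisation of the angeloyl donor to the tigloyl (E) isomer during activation, and slow acylation of the hindered C8 hydroxyl. Fallback (the Z alkene is built on the ester instead of being transferred): setting out from 33, esterification with 2-[bis(2,2,2-trifluoroethoxy)phosphoryl]propanoic acid (DCC, DMAP cat., CH2Cl2) gives the phosphonopropionate ester F7. Still–Gennari olefination (KN(SiMe3)2, 18-crown-6, THF, −78 °C; then acetaldehyde) should give the Z-configured 2-methylbut-2-enoate, returning to the route at 36.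

Further compounds
F1 | step 16 | (4Z,6S,7S,8R,10R,11S)-8-(tert-butyldimethylsilyloxy)-6,12-dihydroxy-3,10-epoxygermacra-2,4-dien-1-one (6-epimer of 30) | CC(C)(C)[Si](C)(C)O[C@@H]1C[C@@]2(C)OC(=CC2=O)/C(C)=C\[C@H](O)[C@@H]1[C@H](C)CO
F2 | step 16 | (4Z,6S,7S,8R,10R,11S)-8-(tert-butyldimethylsilyloxy)-3,10-epoxy-1-oxogermacra-2,4-dien-12,6-olide (6-epimer of 32) | CC(C)(C)[Si](C)(C)O[C@@H]1C[C@@]2(C)OC(=CC2=O)/C(C)=C\[C@@H]2OC(=O)[C@@H](C)[C@@H]21
F3 | step 16 | (4Z,6S,7S,8R,10R,11S)-8-(tert-butyldimethylsilyloxy)-6-hydroxy-1-oxo-3,10-epoxygermacra-2,4-dien-12-oic acid | CC(C)(C)[Si](C)(C)O[C@@H]1C[C@@]2(C)OC(=CC2=O)/C(C)=C\[C@H](O)[C@@H]1[C@H](C)C(=O)O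
F4 | step 15 | (3R,5R)-5-(tert-butyldimethylsilyloxy)-3-hydroxy-5-[(3R,4S)-2-methoxy-4-methyltetrahydrofuran-3-yl]-3-methylpentan-2-one | CC(C)(C)[Si](C)(C)O[C@H](C[C@@](C)(O)C(C)=O)[C@@H]1C(OC)OC[C@H]1C
F5 | step 15 | (1Z,6R,8R)-8-(tert-butyldimethylsilyloxy)-3,6-dihydroxy-1-iodo-8-[(3R,4S)-2-methoxy-4-methyltetrahydrofuran-3-yl]-2,6-dimethyloct-1-en-5-one (mixture at C3) | CC(C)(C)[Si](C)(C)O[C@H](C[C@@](C)(O)C(=O)CC(O)/C(C)=C\I)[C@@H]1C(OC)OC[C@H]1C
F6 | step 15 | (1Z,6R,8R)-8-(tert-butyldimethylsilyloxy)-6-hydroxy-1-iodo-8-[(3R,4S)-2-methoxy-4-methyltetrahydrofuran-3-yl]-2,6-dimethyloct-1-ene-3,5-dione | CC(C)(C)[Si](C)(C)O[C@H](C[C@@](C)(O)C(=O)CC(=O)/C(C)=C\I)[C@@H]1C(OC)OC[C@H]1C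
F7 | step 19 | 8-O-{2-[bis(2,2,2-trifluoroethoxy)phosphoryl]propanoyl} ester of 33 (mixture at the phosphonate carbon) | CC(C(=O)O[C@@H]1C[C@@]2(C)OC(=CC2=O)/C(C)=C\[C@H]2OC(=O)[C@@H](C)[C@@H]21)P(=O)(OCC(F)(F)F)OCC(F)(F)F
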